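**Retrosynthetic overview**
- The last step is hydrogenolysis of four aryl benzyl ethers from the tetra-O-benzyl spiroketal.
- The strategy rests on one feature: the spiroketal carbon C2 (shared by dihydrobenzofuran rings A and B) and C2 of the ring-C benzofuran are 1,4-related through C3H–CH2, with the ring-B aryl on C3. This four-carbon unit is a masked 3-aryl-2,5-dialkylfuran, so the three O-heterocycles are traced back to an achiral 2,5-bis(arylmethyl)-3-arylfuran, and one acid cascade closes ring A, then ring B (spiroketal), then ring C (benzofuran).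
- The furan is built on 3-bromofuran-2-carbaldehyde with ketone-tolerant reactions only, because the isovaleryl ketones would not survive aryl- or furyl-lithium steps. CHO becomes the ring-A arylmethyl by Hantzsch-ester reductive alkylation, C3–Br the ring-B aryl by borylation and Suzuki coupling, and C5–H the ring-C arylmethyl by quinone-methide Friedel–Crafts alkylation.
- All three aryl units come from phlorisovalerophenone. Rings A and B use its 4-O-benzyl ether; ring C uses its 2,6-di-O-benzyl ether, so that only the para-OH of ring C is free to close.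

Key step: step 13

Assumption: the sense of induction of the confined acid cannot be predicted for this substrate; the route is written for the catalyst enantiomer that gives the (2R,3S) product, and a first run shows which one that is.

**Route**

Step 1
Reactants: 1 phloroglucinol; 2 isovaleryl chloride
Product: 3 3-methyl-1-(2,4,6-trihydroxyphenyl)butan-1-one (phlorisovalerophenone)
Conditions: AlCl3, PhNO2, rt to 65 °C; then aq. HCl
Reagents that add atoms: isovaleryl chloride 2, CC(C)CC(Cl)=O
Why: Friedel–Crafts C-acylation of the symmetrical, highly activated phloroglucinol ring should stop at the mono-ketone because the first acyl group deactivates the nucleus.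

Step 2
Reactants: 3 phlorisovalerophenone; 4 benzyl bromide
Product: 5 1-[4-(benzyloxy)-2,6-dihydroxyphenyl]-3-methylbutan-1-one
Conditions: BnBr (1.0 equiv), K2CO3, acetone, rt
Reagents that add atoms: benzyl bromide 4, BrCc1ccccc1
Why: Williamson ether synthesis in which the 4-OH, the most acidic hydroxyl and the only one not hydrogen-bonded to the ketone, should be alkylated first by one equivalent of halide.

Step 3
Reactants: 5 1-[4-(benzyloxy)-2,6-dihydroxyphenyl]-3-methylbutan-1-one; 6 3-bromofuran-2-carbaldehyde
Product: 8 1-{4-(benzyloxy)-3-[(3-bromofuran-2-yl)methyl]-2,6-dihydroxyphenyl}-3-methylbutan-1-one, via ortho-quinone methide 7 (not isolated)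
Conditions: Hantzsch ester (1.2 equiv), L-proline (20 mol%), CH2Cl2/EtOH, rt
Reagents that add atoms: none
Why: Three-component reductive alkylation (Knoevenagel-type condensation to ortho-quinone methide 7, then Hantzsch-ester transfer hydrogenation), in which the nuclear carbon of the vinylogous acid 5 is the nucleophile, the two free ring positions of 5 are equivalent, and the neutral conditions spare the ketone, the aryl bromide and the furan.

Step 4
Reactants: 5 1-[4-(benzyloxy)-2,6-dihydroxyphenyl]-3-methylbutan-1-one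
Product: 9 1-[4-(benzyloxy)-3-bromo-2,6-dihydroxyphenyl]-3-methylbutan-1-one
Conditions: NBS (1.0 equiv), CH2Cl2, −20 °C
Reagents that add atoms: N-bromosuccinimide, O=C1CCC(=O)N1Br
Why: Electrophilic aromatic bromination at one of the two equivalent free ring positions, the first bromine slowing a second substitution.

Step 5
Reactants: 8 1-{4-(benzyloxy)-3-[(3-bromofuran-2-yl)methyl]-2,6-dihydroxyphenyl}-3-methylbutan-1-one
Product: 10 1-{4-(benzyloxy)-2,6-dihydroxy-3-{[3-(4,4,5,5-tetramethyl-1,3,2-dioxaborolan-2-yl)furan-2-yl]methyl}phenyl}-3-methylbutan-1-one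
Conditions: B2pin2, Pd(dppf)Cl2 (cat.), KOAc, dioxane, 85 °C
Reagents that add atoms: bis(pinacolato)diboron, CC1(C)OB(OC1(C)C)B1OC(C)(C)C(C)(C)O1
Why: Miyaura borylation of the 3-bromofuran with acetate as base leaves ketone and phenols alone, and it puts boron on the furan so that no protodeboronation-prone 2,6-dioxygenated arylboron reagent is needed.

Step 6
Reactants: 10 furan-3-boronic ester; 9 1-[4-(benzyloxy)-3-bromo-2,6-dihydroxyphenyl]-3-methylbutan-1-one
Product: 11 1-{4-(benzyloxy)-3-[(3-{6-(benzyloxy)-2,4-dihydroxy-3-(3-methylbutanoyl)phenyl}furan-2-yl)methyl]-2,6-dihydroxyphenyl}-3-methylbutan-1-one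
Conditions: XPhos Pd G3 (cat.), K3PO4, dioxane/H2O, 70 °C
Reagents that add atoms: none
Why: Suzuki–Miyaura coupling with a bulky dialkylbiarylphosphine catalyst, which is the ligand class suited to electron-rich, ortho-oxygenated aryl bromides and unprotected phenols.

Step 7
Reactants: 3 phlorisovalerophenone
Product: 12 1-[2,6-dihydroxy-4-(methoxymethoxy)phenyl]-3-methylbutan-1-one
Conditions: MOMCl (1.05 equiv), iPr2NEt, CH2Cl2, 0 °C
Reagents that add atoms: chloromethyl methyl ether, COCCl
Why: Selective O-alkylation (MOM protection) of the most acidic, non-chelated 4-OH, which must later be the only free hydroxyl of ring C.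

Step 8
Reactants: 12 1-[2,6-dihydroxy-4-(methoxymethoxy)phenyl]-3-methylbutan-1-one; 4 benzyl bromide
Product: 13 1-[2,6-bis(benzyloxy)-4-(methoxymethoxy)phenyl]-3-methylbutan-1-one
Conditions: BnBr (2.5 equiv), K2CO3, DMF, 60 °C
Reagents that add atoms: benzyl bromide 4, BrCc1ccccc1
Why: Williamson ether synthesis under forcing conditions alkylates both chelated ortho-hydroxyls while the MOM ether is stable to base.

Step 9
Reactants: 13 1-[2,6-bis(benzyloxy)-4-(methoxymethoxy)phenyl]-3-methylbutan-1-one
Product: 14 1-[2,6-bis(benzyloxy)-4-hydroxyphenyl]-3-methylbutan-1-one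
Conditions: HCl, MeOH, 50 °C
Reagents that add atoms: none
Why: Acid-catalysed acetal exchange with methanol removes the MOM group, the benzyl ethers and the ketone being stable to methanolic HCl.

Step 10
Reactants: 14 1-[2,6-bis(benzyloxy)-4-hydroxyphenyl]-3-methylbutan-1-one
Product: 15 2,4-bis(benzyloxy)-6-hydroxy-3-(3-methylbutanoyl)benzaldehyde
Conditions: MgCl2, Et3N, (CH2O)n, MeCN, reflux; then aq. HCl
Reagents that add atoms: paraformaldehyde (formaldehyde), C=O
Why: Casnati–Skattebøl ortho-formylation, in which the magnesium phenoxide delivers formaldehyde only to a carbon ortho to the free OH (the two such carbons are equivalent) and the chelated salicylaldehyde does not react a second time.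

Step 11
Reactants: 15 2,4-bis(benzyloxy)-6-hydroxy-3-(3-methylbutanoyl)benzaldehyde
Product: 16 1-[2,6-bis(benzyloxy)-4-hydroxy-3-(hydroxymethyl)phenyl]-3-methylbutan-1-one
Conditions: NaBH4, THF/MeOH, −10 °C; neutral work-up
Reagents that add atoms: none
Why: Chemoselective borohydride reduction, the aldehyde being reduced far faster than the di-ortho-substituted, twisted aryl ketone.

Step 12
Reactants: 11 2-(arylmethyl)-3-arylfuran; 16 1-[2,6-bis(benzyloxy)-4-hydroxy-3-(hydroxymethyl)phenyl]-3-methylbutan-1-one
Product: 18 2-{[6-(benzyloxy)-2,4-dihydroxy-3-(3-methylbutanoyl)phenyl]methyl}-3-[6-(benzyloxy)-2,4-dihydroxy-3-(3-methylbutanoyl)phenyl]-5-{[2,4-bis(benzyloxy)-6-hydroxy-3-(3-methylbutanoyl)phenyl]methyl}furan, via ortho-quinone methide 17 (not isolated)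
Conditions: (PhO)2P(O)OH (10 mol%), 4 Å MS, CH2Cl2, 0 °C, slow addition of 16
Reagents that add atoms: none
Why: Brønsted acid-catalysed Friedel–Crafts alkylation through ortho-quinone methide 17, the usual way to 2-(2-hydroxybenzyl)furans, in which C5 is the only free α-position of furan 11 and the weak phosphate acid ionises the trioxygenated benzylic alcohol without protonating the furan ring.

Step 13
Reactants: 18 achiral 2,5-bis(arylmethyl)-3-arylfuran
Product: 21 (2R,3S)-4,4'-bis(benzyloxy)-3-{[4,6-bis(benzyloxy)-5-(3-methylbutanoyl)-1-benzofuran-2-yl]methyl}-6,6'-dihydroxy-7,7'-bis(3-methylbutanoyl)-3H,3'H-2,2'-spirobi[1-benzofuran], via spiro dihydrofuran ketal 19 (not isolated), via keto spiroketal 20 (not isolated)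
Conditions: IDPi (confined chiral imidodiphosphorimidate acid, 5 mol%) of the hand that gives (2R,3S)-21, 5 Å MS, CHCl3, −20 °C
Reagents that add atoms: none
Why: Proposed new method: the strong confined acid protonates furan C3 of 18, the ring-A phenol traps the C2 oxocarbenium (5-exo-trig) to give 19, ionisation of the C2–O(furan) bond unveils the C5 ketone and an aryloxy-stabilised oxocarbenium that the ring-B phenol closes (5-exo-trig) to spiroketal 20, and the ring-C phenol then adds to the ketone (5-exo-trig) and loses water to give the benzofuran. The closest known reactions are the acid-mediated furan ring-opening/benzofuran ring-closure of 2-(2-hydroxybenzyl)furans and the chiral Brønsted acid-catalysed spiroketalisation of hydroxy enol ethers; their merger in one catalytic asymmetric operation is not known. The CH centre stays labile until the spiroketal closes, because the oxocarbenium and its enol ether interconvert, so both centres are fixed together in the ring-B closure inside the chiral ion pair, which selects one face of the planar benzofuranylium ion and so gives (R) at the spiro carbon and (S) at CH. The substrate helps the relative configuration, since the CH2 arm on the CH carbon prefers the side of the ring-A oxygen to the side of the ring-A CH2. Regioselectivity rests on the benzyl ethers, which leave each link with a single free ortho OH, and protonation at C4 instead of C3 leads to the same product through the reverse order of ring closures. Acid strength is the chemoselectivity switch (the phosphate of step 12 leaves the furan intact, the confined acid opens it), and the sieves take up the water so that the ketal is not hydrolysed.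

Step 14
Reactants: 21 tetra-O-benzyl spiroketal
Product: 22 (2R,3S)-3-{[4,6-dihydroxy-5-(3-methylbutanoyl)-1-benzofuran-2-yl]methyl}-4,4',6,6'-tetrahydroxy-7,7'-bis(3-methylbutanoyl)-3H,3'H-2,2'-spirobi[1-benzofuran] (target CNP0169640.1)
Conditions: H2 (1 atm), Pd/C, EtOAc/MeOH, rt; acid-free work-up
Reagents that add atoms: none
Why: Catalytic hydrogenolysis of the four aryl benzyl ethers under neutral conditions should leave the chelated aryl ketones, the benzofuran and the spiroketal (which has no benzylic C–O bond) untouched, and no acid is present that could epimerise the ketal.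

**Compound list**

1 | phloroglucinol (benzene-1,3,5-triol) | Oc1cc(O)cc(O)c1 | starting material
2 | isovaleryl chloride (3-methylbutanoyl chloride) | CC(C)CC(Cl)=O | starting material
3 | phlorisovalerophenone; 3-methyl-1-(2,4,6-trihydroxyphenyl)butan-1-one | CC(C)CC(=O)c1c(O)cc(O)cc1O | intermediate
4 | benzyl bromide | BrCc1ccccc1 | starting material
5 | 1-[4-(benzyloxy)-2,6-dihydroxyphenyl]-3-methylbutan-1-one | CC(C)CC(=O)c1c(O)cc(OCc2ccccc2)cc1O | intermediate
6 | 3-bromofuran-2-carbaldehyde | O=Cc1occc1Br | starting material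
7 | ortho-quinone methide; 5-(benzyloxy)-6-[(3-bromofuran-2-yl)methylidene]-3-hydroxy-2-(3-methylbutanoyl)cyclohexa-2,4-dien-1-one (alkene geometry not defined) | CC(C)CC(=O)C1=C(O)C=C(OCc2ccccc2)C(=Cc2occc2Br)C1=O | intermediate (not isolated)
8 | 1-{4-(benzyloxy)-3-[(3-bromofuran-2-yl)methyl]-2,6-dihydroxyphenyl}-3-methylbutan-1-one | CC(C)CC(=O)c1c(O)cc(OCc2ccccc2)c(Cc2occc2Br)c1O | intermediate
9 | 1-[4-(benzyloxy)-3-bromo-2,6-dihydroxyphenyl]-3-methylbutan-1-one | CC(C)CC(=O)c1c(O)cc(OCc2ccccc2)c(Br)c1O | intermediate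
10 | 1-{4-(benzyloxy)-2,6-dihydroxy-3-{[3-(4,4,5,5-tetramethyl-1,3,2-dioxaborolan-2-yl)furan-2-yl]methyl}phenyl}-3-methylbutan-1-one | CC(C)CC(=O)c1c(O)cc(OCc2ccccc2)c(Cc2occc2B2OC(C)(C)C(C)(C)O2)c1O | intermediate
11 | 2-(arylmethyl)-3-arylfuran; 1-{4-(benzyloxy)-3-[(3-{6-(benzyloxy)-2,4-dihydroxy-3-(3-methylbutanoyl)phenyl}furan-2-yl)methyl]-2,6-dihydroxyphenyl}-3-methylbutan-1-one | CC(C)CC(=O)c1c(O)cc(OCc2ccccc2)c(Cc2occc2-c2c(O)c(C(=O)CC(C)C)c(O)cc2OCc2ccccc2)c1O | intermediate
12 | 1-[2,6-dihydroxy-4-(methoxymethoxy)phenyl]-3-methylbutan-1-one | CC(C)CC(=O)c1c(O)cc(OCOC)cc1O | intermediate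
13 | 1-[2,6-bis(benzyloxy)-4-(methoxymethoxy)phenyl]-3-methylbutan-1-one | CC(C)CC(=O)c1c(OCc2ccccc2)cc(OCOC)cc1OCc1ccccc1 | intermediate
14 | 1-[2,6-bis(benzyloxy)-4-hydroxyphenyl]-3-methylbutan-1-one | CC(C)CC(=O)c1c(OCc2ccccc2)cc(O)cc1OCc1ccccc1 | intermediate
15 | 2,4-bis(benzyloxy)-6-hydroxy-3-(3-methylbutanoyl)benzaldehyde | CC(C)CC(=O)c1c(OCc2ccccc2)cc(O)c(C=O)c1OCc1ccccc1 | intermediate
16 | 1-[2,6-bis(benzyloxy)-4-hydroxy-3-(hydroxymethyl)phenyl]-3-methylbutan-1-one | CC(C)CC(=O)c1c(OCc2ccccc2)cc(O)c(CO)c1OCc1ccccc1 | intermediate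
17 | ortho-quinone methide; 3,5-bis(benzyloxy)-6-methylidene-4-(3-methylbutanoyl)cyclohexa-2,4-dien-1-one | CC(C)CC(=O)C1=C(OCc2ccccc2)C(=C)C(=O)C=C1OCc1ccccc1 | intermediate (not isolated)
18 | achiral cascade precursor; 2-{[6-(benzyloxy)-2,4-dihydroxy-3-(3-methylbutanoyl)phenyl]methyl}-3-[6-(benzyloxy)-2,4-dihydroxy-3-(3-methylbutanoyl)phenyl]-5-{[2,4-bis(benzyloxy)-6-hydroxy-3-(3-methylbutanoyl)phenyl]methyl}furan | CC(C)CC(=O)c1c(O)cc(OCc2ccccc2)c(Cc2oc(Cc3c(O)cc(OCc4ccccc4)c(C(=O)CC(C)C)c3OCc3ccccc3)cc2-c2c(O)c(C(=O)CC(C)C)c(O)cc2OCc2ccccc2)c1O | intermediate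
19 | spiro dihydrofuran ketal: ring A closed as a 3H-benzofuran whose C2 is the former furan C2; that carbon is still bonded to the furan oxygen, C3 carries H and the ring-B aryl, and C4=C5 remains an enol ether (configuration at both centres not yet fixed) | CC(C)CC(=O)c1c(O)cc(OCc3ccccc3)c2c1OC1(C2)OC(Cc3c(O)cc(OCc4ccccc4)c(C(=O)CC(C)C)c3OCc3ccccc3)=CC1c1c(O)c(C(=O)CC(C)C)c(O)cc1OCc1ccccc1 | intermediate (not isolated)
20 | keto spiroketal: (2R,3S)-3H,3'H-2,2'-spirobi[1-benzofuran] with rings A and B closed, and on C3 a CH2–C(=O)–CH2 chain ending in the ring-C aryl with its free OH | CC(C)CC(=O)c1c(O)cc(OCc3ccccc3)c2c1O[C@]1(C2)Oc2c(C(=O)CC(C)C)c(O)cc(OCc3ccccc3)c2[C@@H]1CC(=O)Cc1c(O)cc(OCc2ccccc2)c(C(=O)CC(C)C)c1OCc1ccccc1 | intermediate (not isolated)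
21 | (2R,3S)-4,4'-bis(benzyloxy)-3-{[4,6-bis(benzyloxy)-5-(3-methylbutanoyl)-1-benzofuran-2-yl]methyl}-6,6'-dihydroxy-7,7'-bis(3-methylbutanoyl)-3H,3'H-2,2'-spirobi[1-benzofuran]; spiro carbon R, CH carbon S, CH2 arm cis to the ring-A oxygen | CC(C)CC(=O)c1c(O)cc(OCc3ccccc3)c2c1O[C@]1(C2)Oc2c(C(=O)CC(C)C)c(O)cc(OCc3ccccc3)c2[C@@H]1Cc1cc2c(OCc3ccccc3)c(C(=O)CC(C)C)c(OCc3ccccc3)cc2o1 | intermediate
22 | CNP0169640.1; (2R,3S)-3-{[4,6-dihydroxy-5-(3-methylbutanoyl)-1-benzofuran-2-yl]methyl}-4,4',6,6'-tetrahydroxy-7,7'-bis(3-methylbutanoyl)-3H,3'H-2,2'-spirobi[1-benzofuran] | CC(C)CC(=O)c1c(O)cc(O)c2c1O[C@]1(C2)Oc2c(C(=O)CC(C)C)c(O)cc(O)c2[C@@H]1Cc1cc2c(O)c(C(=O)CC(C)C)c(O)cc2o1 | target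

**Step count**

Total: 14 steps. Longest linear sequence: 9 steps (steps 1, 7, 8, 9, 10, 11, 12, 13, 14).

**Steps most likely to fail**

1. Step 13 (Proposed new method). Several processes can defeat it:
   - the ring-A oxocarbenium may lose its benzylic proton and aromatise to a benzofuran before the ring-B phenol closes;
   - the finished spiroketal may re-ionise under the catalyst, which erodes the enantiomeric purity and can epimerise the CH centre;
   - the strong acid may transfer benzyl groups.

   Fallback: from 18, p-TsOH in wet dioxane hydrolyses the furan to the 1,4-diketone F1 (furan hydrolysis). Continued heating in toluene with removal of water then gives dehydrative spiroketalisation of the keto-bisphenol and phenol–ketone cyclodehydration to the benzofuran. The product is the racemate of 21, that is 21 together with its mirror-image spiroketal F2, and preparative HPLC on a chiral stationary phase returns the route to 21.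

2. Step 12. The quinone methide may alkylate the free ring carbon of its own parent phenol or of the product faster than furan C5, giving oligomers and over-alkylated material.
   Fallback: from 11, Vilsmeier–Haack formylation (POCl3, DMF, 0 °C) at the only free furan α-position gives the 5-formylfuran F3. A Hantzsch-ester reductive alkylation of the kind used in step 3, with an excess of phenol 14 as the carbon nucleophile, then gives 18 under neutral conditions; compounds 15 to 17 are not needed.

3. Step 3. Condensation of the chelated, acyl-deactivated phenol may be slow, and a second molecule of 5 may add to the quinone methide before hydride transfer, giving a bis-aryl methane.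
   Fallback: from 6, NaBH4 reduction gives (3-bromofuran-2-yl)methanol F4. BF3·OEt2 in dioxane then alkylates the nuclear carbon of 5 (Friedel–Crafts alkylation of an acylphloroglucinol ether by an activated alcohol), and the route is rejoined at 8.

**Further compounds**

F1 | step 13 | 1,4-diketone from hydrolysis of 18 (ring-A aryl–CH2–CO–CH(ring-B aryl)–CH2–CO–CH2–ring-C aryl; racemic at CH) | CC(C)CC(=O)c1c(O)cc(OCc2ccccc2)c(CC(=O)C(CC(=O)Cc2c(O)cc(OCc3ccccc3)c(C(=O)CC(C)C)c2OCc2ccccc2)c2c(O)c(C(=O)CC(C)C)c(O)cc2OCc2ccccc2)c1O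
F2 | step 13 | mirror-image spiroketal, (2S,3R) enantiomer of 21 | CC(C)CC(=O)c1c(O)cc(OCc3ccccc3)c2c1O[C@@]1(C2)Oc2c(C(=O)CC(C)C)c(O)cc(OCc3ccccc3)c2[C@H]1Cc1cc2c(OCc3ccccc3)c(C(=O)CC(C)C)c(OCc3ccccc3)cc2o1
F3 | step 12 | 5-formylfuran; 5-{[6-(benzyloxy)-2,4-dihydroxy-3-(3-methylbutanoyl)phenyl]methyl}-4-[6-(benzyloxy)-2,4-dihydroxy-3-(3-methylbutanoyl)phenyl]furan-2-carbaldehyde | CC(C)CC(=O)c1c(O)cc(OCc2ccccc2)c(Cc2oc(C=O)cc2-c2c(O)c(C(=O)CC(C)C)c(O)cc2OCc2ccccc2)c1O
F4 | step 3 | (3-bromofuran-2-yl)methanol | OCc1occc1Br
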